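33.0 s is how long a living end lasts in the summer run, as I read it from the way the gains between successive readings shrink.

| flask | free monomer | transfer agent | initiator | impurity | remark | time |
|---|---|---|---|---|---|---|
| autumn | 0.010 M | 0.58 mM | 0.50 mM | 0.70 mM | run made earlier |  |
| summer | 0.010 M | 0.77 mM | 0.50 mM | 0.70 mM | run made earlier |  |
| dawn | 0.010 M | 0.96 mM | 0.50 mM | 0.70 mM | run made earlier |  |
| blue | 0.010 M | 1.00 mM | 0.50 mM | 0.70 mM |  | 2.0 min |
| teal | 0.010 M | 0.600 mM | 0.50 mM | 0.70 mM |  | 2.0 min |

- autumn (time / s: monomer in chains / %): 10.0: 8.1; 15.0: 8.4; 40.0: 18.1; 80.0: 20.7
- summer (time / s: monomer in chains / %): 10.0: 7.3; 30.0: 12.8; 50.0: 15.8; 80.0: 17.9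
- dawn (time / s: monomer in chains / %): 10.0: 6.7; 30.0: 11.8; 50.0: 14.3; 80.0: 14.2

(scatter of a reading: 1 percentage point)

- which of the two ends with the longer chains by the average number of monomer units in a chain (chains begun, living or dead) ("neither" if they lie within 10 %) (blue / teal / neither)
- average number of monomer units in a chain (chains begun, living or dead) at the end, blue
- average number of monomer units in a chain (chains begun, living or dead) at the end, teal

- the average divides the monomer in chains by the number of chains begun, living and dead together
- steps thought possible: free monomer + initiator -> living end + monomer in chains; free monomer + living end -> monomer in chains + living end; living end + transfer agent -> dead chain; living end -> dead end A; initiator + impurity -> spent initiator B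
- the earlier runs do not show the number of chains; that part of a forecast is a guess

Chain length is a contest between two rates per living end: adding free monomer and meeting transfer agent. I count transfer as the ending step, since the last reading is higher in the autumn run, with less transfer agent, than in the dawn run. The number of living ends cancels in this ratio.

To measure the ratio, I use the summer run. At its first reading, 12 percentage points is still to come, so the curve ends near 19.4 %. Run back to zero, it leaves a burst of 3.02 %, which I take as one monomer per chain begun. Each chain in the summer run therefore adds, by this reading, 5.43 units after its first, the kinetic chain length. Dividing that by [free monomer]/[transfer agent] gives the growth-to-transfer ratio, 0.418.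

My rule, with [free monomer] and [transfer agent] as charged, is length = 1 + ratio × [free monomer]/[transfer agent]. It gives 5.18 for blue and 7.97 for teal, so teal is longer. With a burst of that size and a scatter of 1 point, both lengths are rough.

The forecast says teal, with 5 for blue and 7.2 for teal. On the count of chains it says: “The number of chains is the guess.” My teal length is higher than the forecast's.

The flask gives teal, with 6.40 for blue and 9.48 for teal, both above what my ratio gave.

    free monomer + initiator → living end + monomer in chains (k = 230 /M/s)
    free monomer + living end → monomer in chains + living end, rate k2*[living end]*[free monomer] (k = 26.0 /M/s)
    living end + transfer agent → dead chain (kL = 47.0 /M/s)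
    living end → dead end A (k = 0.00200 /s)
    initiator + impurity → spent initiator B (k = 4300 /M/s)

At the charge of blue, a living end adds free monomer at 0.260 /s and meets transfer agent at 0.0470 /s, so growth is faster by a factor of 5.53. A neighbour flask is blue with 0.0020 M of initiator, and [free monomer]/[transfer agent] as charged is unchanged, so 0.418 gives the same 5.18 there. The computed length in that neighbour flask is 6.10, with 82.1 % monomer in chains, beside 6.40 in blue.

(The runs are simulated for substances that don't exist; the scatter is artificial.)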